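The ratio to look at first is G to Q in the autumn charge, 2.50. Q is the limiting reagent, so the bench habit is to call G constant and treat the flask as pseudo-first-order.

| flask | Q | G | L | E | time |
|---|---|---|---|---|---|
| autumn | 120 mM | 300 mM | 0.600 mM |  |  |
| noon | 60.0 mM | 240 mM | 0.600 mM |  |  |
| midnight | 120 mM | 450 mM | 0.600 mM |  |  |
| dusk | 120 mM | 300 mM | 0.600 mM | 60.0 mM |  |
| winter | 120 mM | 300 mM | 0.600 mM |  | 10 h |

| autumn run: time / h | autumn run: [E] / mM | noon run: time / h | noon run: [E] / mM | midnight run: time / h | midnight run: [E] / mM | dusk run: time / h | dusk run: [E] / mM |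
|---|---|---|---|---|---|---|---|
| 0.68 | 33.8 | 0.68 | 14.1 | 0.68 | 46.6 | 0.68 | 94.2 |
| 1.4 | 56.3 | 1.4 | 24.8 | 1.4 | 74.6 | 1.4 | 116.6 |
| 2.0 | 70.2 | 2.0 | 32.3 | 2.0 | 89.8 | 2.0 | 130.8 |
| 2.7 | 82.3 | 2.7 | 38.4 | 2.7 | 100.1 | 2.7 | 142.9 |
| 3.4 | 91.1 | 3.4 | 42.9 | 3.4 | 106.6 | 3.4 | 150.6 |
| 4.1 | 97.4 | 4.1 | 46.0 | 4.1 | 111.2 | 4.1 | 157.5 |

(scatter of a reading: 0.6 mM)

- Overall: Q + G -> E, with L as catalyst.
- Constant volume, constant temperature.
- "The second partner" is G.
- An order is taken over about fifteen percent of the charge, up and down.

- how the opening rate goes with [Q] round the charge of the autumn run: the exponent of the rate at two percent of Q gone to E (one fixed amount of E, the same in the runs compared)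
- how the opening rate goes with [G] round the charge of the autumn run: the exponent of the rate at two percent of Q gone to E
- the noon run starts with 60.0 mM less of Q and of G than the autumn run, and with no E. Compared where both hold the same amount of Q, once fifteen percent of what the noon run was charged with has turned into E, is the noon run faster, slower or alike (within a tenth)?
- E in the winter run at 10 h, as a share of the Q charged

Soften that habit a little: over a stretch of curve, replace Q and G by their means. Over the first autumn reading this gives:

rate 49.7 mM/h ÷ (mean Q 103 mM × mean G 283 mM) = 1.70 /M/h

Call this the pair constant: the rate of making E divided by mean Q and mean G. The same reckoning on the first reading of the noon run gives 1.68 /M/h, and on that of the midnight run 1.66 /M/h. The constant barely moves while Q and G change, so my reckoning takes the rate as first power in each, orders 1 and 1.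

By its first reading the dusk flask had made 34.2 mM of new E, against 33.8 mM in the autumn flask. That gap is less than the scatter of one reading, so this first dusk reading shows no effect of added E on the rate. The noon charge has the same excess of G over Q as the autumn charge, 180 mM, so equal Q means equal G, and I expect the two alike.

Now the border. The winter flask has the autumn charge, and using up its Q would take G from 300 mM down to 180 mM, a fall of 40.0 %. Holding G at those two ends leaves 0.610 % or 4.69 % of Q at 10 h, and the mean 240 mM gives a yield of 98.3 %. You should not trust that mean, since at 4.1 h the autumn flask already holds less G than it, with 5.90 h still to run. So restart the rule from that reading, where G can fall by only 11.2 %: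

Q 22.6 mM, mean G 191 mM, Q left 3.31 mM

That makes my yield 97.2 %.

The forecast gives orders 1 and 1, alike, and 97.3 %, holding that “added E neither inhibits nor reverses the reaction”.

The flask gives orders 1.0 in Q and 1.0 in G, the noon run alike with the autumn run at equal Q, and 97.3 % in the winter flask, and the best power law over the runs has order 1.0 in G.

    2 L ⇌ L2, settled at all times (58000 /M)
    L + Q + G → E + L (16270 /M²/h)
    Q + G → E (0.6228 /M/h)

Now put the pair constant on the midnight flask. To make half of its Q, with mean Q 90.0 mM and mean G 420 mM, it predicts 0.932 h, and the midnight run got there at 0.966 h.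

The earlier runs and the new flask are simulated for substances that don't exist; noise was put on by code.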